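**Strategy.** Everything rests on building the carbocycle of unit B (the 8-hydroxychromone half) by benzannulation. Its four contiguous substituents are the oxygens on C8' and C8a', the C4' acyl carbon on C4a' and the aryl link at C5'. This is the pattern that a 1,2-dioxygenated vinylketene silyl acetal and an alkynyl ketone deliver, so the ring is cut across C5'-C6' and C4a'-C8a'. One cycloaddition-aromatisation should close this benzene ring, set the biaryl bond's environment and release a 2-hydroxyaryl methyl ketone for the second pyranone. The precursor is the complete unit A chromone, O7-methylated, carrying a 3-oxobut-1-ynyl group at C6.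

Key step: step 7

Assumption: the biaryl axis has only one non-hydrogen ortho substituent on each ring and is taken as freely rotating, so the target has no stereogenic element. Compounds 6, 7 and 13 are racemic and their stereocentres are erased later.

Remark: the diene needs a four-carbon ester, since a methoxyacetate alone cannot supply the vinyl terminus. Methyl 2-methoxybut-2-enoate is therefore made first by olefination.

**Route**

Step 1
Reactants: 1 1-(5-bromo-2,4-dihydroxyphenyl)ethanone
Product: 2 1-(5-bromo-2-hydroxy-4-methoxyphenyl)ethanone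
Conditions: MeI (1.05 equiv), K2CO3, acetone, 56 °C
Reagents that add atoms: iodomethane, CI
Why: Williamson etherification should occur only at the 4-OH, which is the more acidic phenol, because the 2-OH is held in a hydrogen bond to the ketone; the methyl ether later keeps the C7 oxygen from adding to the ortho alkyne.

Step 2
Reactants: 2 1-(5-bromo-2-hydroxy-4-methoxyphenyl)ethanone; 3 ethyl 3-phenylpropanoate
Product: 5 6-bromo-7-methoxy-2-(2-phenylethyl)chromen-4-one, via diketone 4 (not isolated)
Conditions: NaH (4 equiv), 3 (1.5 equiv), THF, 65 °C; then AcOH, conc. HCl, 65 °C, same flask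
Reagents that add atoms: none
Why: Crossed Claisen condensation of the phenoxide-enolate dianion with the ester should give the 1,3-diketone, and acid-catalysed cyclodehydration of such diketones is the standard entry to 2-alkylchromones.

Step 3
Reactants: 5 6-bromo-7-methoxy-2-(2-phenylethyl)chromen-4-one; 6 but-3-yn-2-ol (racemic)
Product: 7 6-(3-hydroxybut-1-ynyl)-7-methoxy-2-(2-phenylethyl)chromen-4-one (racemic)
Conditions: PdCl2(PPh3)2 (5 mol%), CuI (10 mol%), Et3N, DMF, 80 °C
Reagents that add atoms: none
Why: Sonogashira coupling of the aryl bromide with the free propargylic alcohol installs all four carbons of the future ynone at once and avoids the amine-sensitive but-3-yn-2-one as coupling partner.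

Step 4
Reactants: 7 6-(3-hydroxybut-1-ynyl)-7-methoxy-2-(2-phenylethyl)chromen-4-one
Product: 8 7-methoxy-6-(3-oxobut-1-ynyl)-2-(2-phenylethyl)chromen-4-one
Conditions: activated MnO2 (excess), CH2Cl2, rt
Reagents that add atoms: none
Why: MnO2 oxidation of an activated propargylic secondary alcohol is neutral and selective, so the chromone and the new ynone should be left untouched while the carbinol stereocentre disappears.

Step 5
Reactants: 9 methyl 2-(dimethoxyphosphoryl)-2-methoxyacetate; 10 acetaldehyde
Product: 11 methyl 2-methoxybut-2-enoate (Z isomer drawn; a geometric mixture serves equally)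
Conditions: NaH, THF, 0 °C; then MeCHO, 0 °C to rt; distillation
Reagents that add atoms: none
Why: Horner-Wadsworth-Emmons olefination of the stabilised alpha-methoxy phosphonate anion with an unhindered aldehyde should give the 2-methoxy enoate reliably.

Step 6
Reactants: 11 methyl 2-methoxybut-2-enoate
Product: 12 (1E)-1,2-dimethoxy-1-(trimethylsilyloxy)buta-1,3-diene (geometry at C1 is erased on aromatisation, so the 1Z isomer serves equally)
Conditions: LiN(iPr)2 (commercial solution), THF/DMPU, -78 °C; then Me3SiCl, -78 °C to rt; filtration under argon, distillation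
Reagents that add atoms: chlorotrimethylsilane, C[Si](C)(C)Cl
Why: Gamma-deprotonation of the enoate to the extended enolate and O-silylation is the standard preparation of 1-alkoxy-1-silyloxybuta-1,3-dienes, with DMPU suppressing conjugate addition of the amide base.

Step 7
Reactants: 8 7-methoxy-6-(3-oxobut-1-ynyl)-2-(2-phenylethyl)chromen-4-one; 12 (1E)-1,2-dimethoxy-1-(trimethylsilyloxy)buta-1,3-diene
Product: 15 6-(2-acetyl-3-hydroxy-4-methoxyphenyl)-7-methoxy-2-(2-phenylethyl)chromen-4-one, via cyclohexadiene cycloadduct 13 (not isolated), via aryl trimethylsilyl ether 14 (not isolated)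
Conditions: 12 (3 equiv), toluene, 100 °C, sealed tube; then 1 M HCl, THF, rt
Reagents that add atoms: none
Why: The electron-rich diene 12 (largest HOMO coefficient at its CH2 terminus) and ynone 8 (largest LUMO coefficient at the aryl-bearing beta-carbon) should combine in a normal-demand, strongly asynchronous (4+2) cycloaddition, or in its stepwise limit a Michael addition followed by closure of the allenolate onto the oxocarbenium carbon, to give cyclohexa-1,4-diene 13, which aromatises by 1,4-loss of methanol from the mixed acetal carbon to silyl ether 14 and is cleaved to phenol 15 on acidic work-up. The closest known reaction type is the Diels-Alder benzannulation of 1-alkoxy-1-silyloxybuta-1,3-dienes with acetylenic ketones and esters to ortho-acyl phenols. The unit B benzene ring is closed by intermolecular (4+2) cycloaddition, C5'-C6' and C4a'-C8a' arising in the same event (a 6-exo-trig closure onto the oxocarbenium carbon if the process is stepwise). No stereocentre survives, since the acetal carbon of 13 is formed racemic and is flattened on aromatisation. The step needs head-to-head regiochemistry and chemoselectivity for the alkyne: the matched polarisation of both partners secures the first, and the second follows because the chromone C2=C3 bond is a trisubstituted, oxygen-deactivated vinylogous ester and a far poorer 2-pi partner than the ynone. The C7 methyl ether prevents the ortho oxygen from adding to the activated alkyne.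

Step 8
Reactants: 15 6-(2-acetyl-3-hydroxy-4-methoxyphenyl)-7-methoxy-2-(2-phenylethyl)chromen-4-one; 16 3-phenylpropanoyl chloride
Product: 17 2-acetyl-6-methoxy-3-[7-methoxy-4-oxo-2-(2-phenylethyl)chromen-6-yl]phenyl 3-phenylpropanoate
Conditions: 16 (1.5 equiv), Et3N, DMAP (cat.), CH2Cl2, 0 °C to rt
Reagents that add atoms: none
Why: DMAP-catalysed esterification of the chelated phenol places the acyl group for an intramolecular shift, so that neither excess strong base nor a free acylating agent has to meet the base-sensitive unit A pyranone in the next step.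

Step 9
Reactants: 17 2-acetyl-6-methoxy-3-[7-methoxy-4-oxo-2-(2-phenylethyl)chromen-6-yl]phenyl 3-phenylpropanoate
Product: 19 7-methoxy-6-[8-methoxy-4-oxo-2-(2-phenylethyl)chromen-5-yl]-2-(2-phenylethyl)chromen-4-one, via pentane-1,3-dione 18 (not isolated)
Conditions: KOtBu (2.5 equiv), THF, 0 °C to rt; then AcOH, conc. HCl, 60 °C, same flask
Reagents that add atoms: none
Why: In the Baker-Venkataraman rearrangement the methyl ketone enolate should attack the neighbouring aryl ester through a six-membered transition state to give the 1,3-diketone, which the acid then closes to the unit B pyranone by cyclodehydration, reclosing at the same time any unit A pyranone opened by base.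

Step 10
Reactants: 19 7-methoxy-6-[8-methoxy-4-oxo-2-(2-phenylethyl)chromen-5-yl]-2-(2-phenylethyl)chromen-4-one
Product: 20 7-hydroxy-6-[8-hydroxy-4-oxo-2-(2-phenylethyl)chromen-5-yl]-2-(2-phenylethyl)chromen-4-one
Conditions: BBr3 (8 equiv), CH2Cl2, -78 °C to rt; then MeOH, water
Reagents that add atoms: none
Why: Lewis acid-mediated cleavage of aryl methyl ethers with BBr3 should free both phenols in one operation, the pyranones and the saturated phenylethyl chains being inert to it.

**Compound list**

1 | 1-(5-bromo-2,4-dihydroxyphenyl)ethanone | CC(=O)c1cc(Br)c(O)cc1O | starting material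
2 | 1-(5-bromo-2-hydroxy-4-methoxyphenyl)ethanone | CC(=O)c1cc(Br)c(OC)cc1O | intermediate
3 | ethyl 3-phenylpropanoate | CCOC(=O)CCc1ccccc1 | starting material
4 | 1-(5-bromo-2-hydroxy-4-methoxyphenyl)-5-phenylpentane-1,3-dione | COc1cc(O)c(C(=O)CC(=O)CCc2ccccc2)cc1Br | intermediate (not isolated)
5 | 6-bromo-7-methoxy-2-(2-phenylethyl)chromen-4-one | COc1cc2oc(CCc3ccccc3)cc(=O)c2cc1Br | intermediate
6 | but-3-yn-2-ol (racemic) | CC(O)C#C | starting material
7 | 6-(3-hydroxybut-1-ynyl)-7-methoxy-2-(2-phenylethyl)chromen-4-one (racemic) | COc1cc2oc(CCc3ccccc3)cc(=O)c2cc1C#CC(C)O | intermediate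
8 | 7-methoxy-6-(3-oxobut-1-ynyl)-2-(2-phenylethyl)chromen-4-one | COc1cc2oc(CCc3ccccc3)cc(=O)c2cc1C#CC(C)=O | intermediate
9 | methyl 2-(dimethoxyphosphoryl)-2-methoxyacetate | COC(=O)C(OC)P(=O)(OC)OC | starting material
10 | acetaldehyde | CC=O | starting material
11 | methyl (2Z)-2-methoxybut-2-enoate | C/C=C(\OC)C(=O)OC | intermediate
12 | (1E)-1,2-dimethoxy-1-(trimethylsilyloxy)buta-1,3-diene | C=C/C(OC)=C(/OC)O[Si](C)(C)C | intermediate
13 | 6-[2-acetyl-3,4-dimethoxy-3-(trimethylsilyloxy)cyclohexa-1,4-dien-1-yl]-7-methoxy-2-(2-phenylethyl)chromen-4-one (racemic) | COc1cc2oc(CCc3ccccc3)cc(=O)c2cc1C1=C(C(C)=O)C(OC)(O[Si](C)(C)C)C(OC)=CC1 | intermediate (not isolated)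
14 | 6-[2-acetyl-4-methoxy-3-(trimethylsilyloxy)phenyl]-7-methoxy-2-(2-phenylethyl)chromen-4-one | COc1cc2oc(CCc3ccccc3)cc(=O)c2cc1-c1ccc(OC)c(O[Si](C)(C)C)c1C(C)=O | intermediate (not isolated)
15 | 6-(2-acetyl-3-hydroxy-4-methoxyphenyl)-7-methoxy-2-(2-phenylethyl)chromen-4-one | COc1cc2oc(CCc3ccccc3)cc(=O)c2cc1-c1ccc(OC)c(O)c1C(C)=O | intermediate
16 | 3-phenylpropanoyl chloride | O=C(Cl)CCc1ccccc1 | starting material
17 | 2-acetyl-6-methoxy-3-[7-methoxy-4-oxo-2-(2-phenylethyl)chromen-6-yl]phenyl 3-phenylpropanoate | COc1cc2oc(CCc3ccccc3)cc(=O)c2cc1-c1ccc(OC)c(OC(=O)CCc2ccccc2)c1C(C)=O | intermediate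
18 | 1-{2-hydroxy-3-methoxy-6-[7-methoxy-4-oxo-2-(2-phenylethyl)chromen-6-yl]phenyl}-5-phenylpentane-1,3-dione | COc1cc2oc(CCc3ccccc3)cc(=O)c2cc1-c1ccc(OC)c(O)c1C(=O)CC(=O)CCc1ccccc1 | intermediate (not isolated)
19 | 7-methoxy-6-[8-methoxy-4-oxo-2-(2-phenylethyl)chromen-5-yl]-2-(2-phenylethyl)chromen-4-one | COc1cc2oc(CCc3ccccc3)cc(=O)c2cc1-c1ccc(OC)c2oc(CCc3ccccc3)cc(=O)c12 | intermediate
20 | 7-hydroxy-6-[8-hydroxy-4-oxo-2-(2-phenylethyl)chromen-5-yl]-2-(2-phenylethyl)chromen-4-one | O=c1cc(CCc2ccccc2)oc2cc(O)c(-c3ccc(O)c4oc(CCc5ccccc5)cc(=O)c34)cc12 | target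

**Step count**

Total: 10 steps (steps 2 and 9 each run two operations in one flask).
Longest linear sequence: 8 steps (1, 2, 3, 4, 7, 8, 9, 10); the diene branch (steps 5 and 6) joins at step 7.

**Steps most likely to fail**

Step 7. The cycloaddition onto the electron-rich, ortho-substituted aryl ynone may be slower than hydrolysis or oligomerisation of the diene. Aromatisation may also proceed by loss of silanol and leave the aryl methyl ether. The fallback forms the biaryl bond by cross-coupling in place of ring construction. Setting out from 5, Miyaura borylation (B2pin2, Pd(dppf)Cl2, KOAc, dioxane, 90 °C) should give the pinacol boronate 7-methoxy-2-(2-phenylethyl)-6-(4,4,5,5-tetramethyl-1,3,2-dioxaborolan-2-yl)chromen-4-one F1. Ring bromination of commercial 1-(2,3-dimethoxyphenyl)ethanone with N-bromosuccinimide in MeCN, directed para to the 3-methoxy group, should give 1-(6-bromo-2,3-dimethoxyphenyl)ethanone F2. Suzuki-Miyaura coupling of F1 with F2 (Pd(OAc)2, SPhos, K3PO4, toluene/water, 90 °C) should give 6-(2-acetyl-3,4-dimethoxyphenyl)-7-methoxy-2-(2-phenylethyl)chromen-4-one F3. Chelation-controlled cleavage of the methoxy group ortho to the acetyl with BCl3 (CH2Cl2, -78 to 0 °C) then returns to the route at 15.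

Step 9. Under the basic acyl shift the aryl ester may fragment through enolisation toward a ketene and return the phenol. The unit A pyranone may also be deprotonated at its side chain or opened. The fallback is a base-free enaminone route. Setting out from 15, the amide acetal 1,1-dimethoxy-N,N-dimethyl-3-phenylpropan-1-amine F4 is used, made from N,N-dimethyl-3-phenylpropanamide by O-methylation with dimethyl sulfate and then NaOMe. Heating 15 with F4 in toluene at 110 °C should condense it with the acetyl methyl group to the enaminone (2E)-3-(dimethylamino)-1-{2-hydroxy-3-methoxy-6-[7-methoxy-4-oxo-2-(2-phenylethyl)chromen-6-yl]phenyl}-5-phenylpent-2-en-1-one F5. Warming F5 in AcOH should close the pyranone with loss of dimethylamine and rejoin the route at 19.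

Step 3. Oxidative addition of zerovalent palladium into the electron-rich C6-Br bond next to the methoxy group may be slow at temperatures that the propargylic alcohol and the pyranone tolerate, so that copper-mediated homocoupling consumes the alkyne. The fallback changes the electrophile. Setting out from 5, copper-catalysed halogen exchange (CuI, N,N'-dimethylethylenediamine, NaI, dioxane, 110 °C) should give 6-iodo-7-methoxy-2-(2-phenylethyl)chromen-4-one F6. F6 should couple with 6 at room temperature under PdCl2(PPh3)2, CuI and Et3N and rejoin the route at 7.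

**Further compounds**

F1 | step 7 | 7-methoxy-2-(2-phenylethyl)-6-(4,4,5,5-tetramethyl-1,3,2-dioxaborolan-2-yl)chromen-4-one | COc1cc2oc(CCc3ccccc3)cc(=O)c2cc1B1OC(C)(C)C(C)(C)O1
F2 | step 7 | 1-(6-bromo-2,3-dimethoxyphenyl)ethanone | CC(=O)c1c(OC)c(OC)ccc1Br
F3 | step 7 | 6-(2-acetyl-3,4-dimethoxyphenyl)-7-methoxy-2-(2-phenylethyl)chromen-4-one | COc1cc2oc(CCc3ccccc3)cc(=O)c2cc1-c1ccc(OC)c(OC)c1C(C)=O
F4 | step 9 | 1,1-dimethoxy-N,N-dimethyl-3-phenylpropan-1-amine | COC(CCc1ccccc1)(OC)N(C)C
F5 | step 9 | (2E)-3-(dimethylamino)-1-{2-hydroxy-3-methoxy-6-[7-methoxy-4-oxo-2-(2-phenylethyl)chromen-6-yl]phenyl}-5-phenylpent-2-en-1-one | COc1cc2oc(CCc3ccccc3)cc(=O)c2cc1-c1ccc(OC)c(O)c1C(=O)/C=C(\CCc1ccccc1)N(C)C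
F6 | step 3 | 6-iodo-7-methoxy-2-(2-phenylethyl)chromen-4-one | COc1cc2oc(CCc3ccccc3)cc(=O)c2cc1I
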